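**Overview**

Cuts, in this order: (a) the hemiketal bond between flavonol O7 and the carbon bearing OH and 4-hydroxyphenyl; (b) the bond from the spiro carbon to that same carbon, which is then an aroyl C=O; (c) the bond from the spiro carbon (C2 of the benzofuran-3(2H)-one ring) to flavonol C8.
Enabling feature: with the dihydrofuran hemiketal ring opened, the spiro carbon C2 lies between the ring ketone C3=O and a 4-hydroxybenzoyl C=O. It is therefore the alpha carbon of a non-enolisable 1,3-diketone, the C-acyl isomer of a flat, achiral 2-(flavonol-8-yl)benzofuran-3-yl 4-oxybenzoate.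
Forward: kaempferol (rings A, B, C) and 4,6-dihydroxybenzofuran-3(2H)-one are bought with their rings in place, perbenzylated, and joined C8–C2 by Negishi coupling. The aroyl group is placed on O3 and shifted to C2, and the dihydrofuran ring, the only ring made, closes last on debenzylation.
Stereochemistry: a chiral isothiourea sets the quaternary carbon in the O-to-C aroyl shift, and the hemiketal carbon follows by reversible, thermodynamically controlled closure on that fixed centre.

Key step: step 8

Assumption 1: the hemiketal epimer drawn is taken to be the most stable ring-chain tautomer of the ring-opened diketone, as expected of a hemiketal that can be handled as one compound.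
Assumption 2: the sense of induction of a new reaction cannot be read from precedent, so HyperBTM is defined as the enantiomer that gives the R product; both antipodes are equally available, and a first run, checked by ECD or anomalous-dispersion crystallography, settles the choice.
Remark on descriptors: the quaternary carbon is R in the ring-opened diketones and S in the target only because the aroyl carbon outranks C3 once it becomes a hemiketal carbon; the arrangement in space is unchanged.

**Route**

Step 1
Reactants: 1 kaempferol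
Product: 2 3,5,7,4'-tetra-O-benzylkaempferol
Conditions: BnBr (6 equiv), K2CO3 (8 equiv), DMF, 70 °C
Reagents that add atoms: benzyl bromide, BrCc1ccccc1
Why: Williamson ether synthesis: the 7-, 4'- and 3-hydroxyls alkylate readily, and surplus benzyl bromide with heat also caps the 5-OH that is hydrogen-bonded to the C4 carbonyl, as is routine for perbenzylation of polyhydroxyflavonols.

Step 2
Reactants: 2 3,5,7,4'-tetra-O-benzylkaempferol
Product: 3 8-iodo-3,5,7,4'-tetra-O-benzylkaempferol
Conditions: NIS (1.1 equiv), TFA (0.3 equiv), MeCN/CH2Cl2, 0 °C to rt, dark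
Reagents that add atoms: N-iodosuccinimide, O=C1CCC(=O)N1I
Why: Electrophilic aromatic iodination: ring A with its three oxygen donors is by far the most electron-rich arene, C3 is blocked, and of the two open sites C6 is walled in by two benzyloxy groups whereas C8 has one benzyloxy group and the small ring oxygen O1 beside it, which matches the known C8 preference of 5,7-dialkoxyflavones (site to be checked by HMBC and NOE).

Step 3
Reactants: 4 4,6-dihydroxybenzofuran-3(2H)-one
Product: 5 4,6-bis(benzyloxy)benzofuran-3(2H)-one
Conditions: BnBr (2.2 equiv), K2CO3 (3 equiv), DMF, rt to 50 °C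
Reagents that add atoms: benzyl bromide, BrCc1ccccc1
Why: Williamson ether synthesis: carbonate ionises the two phenols well before the C2 methylene competes, and only a slight excess of benzyl bromide is used so that C2 and O3 stay untouched, a protection in routine use for aurone precursors.

Step 4
Reactants: 5 4,6-bis(benzyloxy)benzofuran-3(2H)-one
Product: 7 4,6-bis(benzyloxy)-3-(methoxymethoxy)benzofuran, via potassium enolate 6 (not isolated)
Conditions: KN(SiMe3)2 (1.1 equiv), THF, −78 °C; then MOMCl (1.3 equiv), −78 to 0 °C
Reagents that add atoms: chloromethyl methyl ether, COCCl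
Why: Enolate O-alkylation: complete deprotonation by a hindered potassium amide in the cold suppresses self-aldol condensation, and the hard, oxocarbenium-like electrophile reacts at the oxygen of the loosely paired potassium enolate, a site choice reinforced by the gain of benzofuran aromaticity.

Step 5
Reactants: 7 4,6-bis(benzyloxy)-3-(methoxymethoxy)benzofuran; 3 8-iodo-3,5,7,4'-tetra-O-benzylkaempferol
Product: 10 2-(3,5,7,4'-tetra-O-benzylkaempferol-8-yl)-4,6-bis(benzyloxy)-3-(methoxymethoxy)benzofuran, via 2-lithiobenzofuran 8 (not isolated), via benzofuran-2-ylzinc chloride 9 (not isolated)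
Conditions: 7 (1.5 equiv), n-BuLi (1.45 equiv), THF, −78 °C; ZnCl2 (1.6 equiv, THF), −78 °C to rt; then 3 (1.0 equiv), Pd2(dba)3 (2.5 mol %), RuPhos (10 mol %), THF, 65 °C
Reagents that add atoms: none
Why: Directed lithiation, lithium-to-zinc transmetalation and Negishi cross-coupling: C2–H is the most acidic position of a benzofuran and is flanked by O1 and the coordinating OMOM group, the derived arylzinc chloride tolerates the chromone carbonyl, and zerovalent palladium carrying the bulky biarylphosphine RuPhos is an established system for joining heteroarylzinc halides to di-ortho-substituted aryl halides.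

Step 6
Reactants: 10 2-(3,5,7,4'-tetra-O-benzylkaempferol-8-yl)-4,6-bis(benzyloxy)-3-(methoxymethoxy)benzofuran
Product: 11 2-(3,5,7,4'-tetra-O-benzylkaempferol-8-yl)-4,6-bis(benzyloxy)benzofuran-3(2H)-one (racemic; C2 enolisable)
Conditions: 2 M aq HCl, THF (degassed), 40 °C, Ar; crude product kept under Ar and used at once
Reagents that add atoms: none
Why: Acid hydrolysis of a methoxymethyl acetal: the acetal carbon is the most acid-labile site, the freed 3-hydroxybenzofuran tautomerises to the more stable benzofuran-3(2H)-one, the benzyl ethers are inert to dilute acid, exclusion of oxygen guards the doubly activated C2–H against autoxidation, and the racemic C2 centre formed here is erased in the next step.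

Step 7
Reactants: 11 2-(3,5,7,4'-tetra-O-benzylkaempferol-8-yl)-4,6-bis(benzyloxy)benzofuran-3(2H)-one; 12 4-(benzyloxy)benzoyl chloride
Product: 13 2-(3,5,7,4'-tetra-O-benzylkaempferol-8-yl)-4,6-bis(benzyloxy)benzofuran-3-yl 4-(benzyloxy)benzoate (achiral)
Conditions: 12 (1.2 equiv), Et3N (1.5 equiv), CH2Cl2 (degassed), −20 to 0 °C, Ar, no nucleophilic catalyst
Reagents that add atoms: none
Why: Enol ester formation by kinetic O-acylation: the amine generates the delocalised olate reversibly, the hard acid chloride is taken at the exposed oxygen and not at the shielded tertiary C2, the product gains benzofuran aromaticity, and the absence of any nucleophilic catalyst keeps an uncontrolled racemic shift to carbon from starting.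

Step 8
Reactants: 13 2-(3,5,7,4'-tetra-O-benzylkaempferol-8-yl)-4,6-bis(benzyloxy)benzofuran-3-yl 4-(benzyloxy)benzoate
Product: 15 (R)-2-[4-(benzyloxy)benzoyl]-2-(3,5,7,4'-tetra-O-benzylkaempferol-8-yl)-4,6-bis(benzyloxy)benzofuran-3(2H)-one, via N-aroyl isothiouronium olate ion pair 14 (not isolated)
Conditions: HyperBTM [cis-3-isopropyl-2-phenyl-3,4-dihydro-2H-benzo[4,5]thiazolo[3,2-a]pyrimidine] (20 mol %) of the enantiomeric series that gives the R product, toluene, 4 Å MS, 50 °C, Ar; recrystallisation to raise the enantiomeric purity if needed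
Reagents that add atoms: none
Why: Proposed new method: the imine-type nitrogen of the isothiourea adds to the ester carbonyl of 13 and expels the aromatic 2-aryl-4,6-dialkoxybenzofuran-3-olate, a leaving group of phenolate quality, to give the tight ion pair 14, in which the N-aroyl isothiouronium is locked flat by its 1,5 O···S contact and screened on one face by the pseudoaxial phenyl group; the olate then attacks the acyl carbon through its electron-rich C2, so that the C2–C(=O)Ar bond forms in place of the O3–acyl bond and the catalyst is released. The closest known reaction type is the catalytic enantioselective Steglich or Black O-to-C acyl/carboxyl rearrangement of O-acylated azlactones, benzofuran-2(3H)-ones and oxindoles with chiral nucleophilic catalysts; new here are the benzofuran-3-yl ester, the aroyl migrating group and a migration terminus bearing a di-ortho-substituted aryl group. No ring is closed in this step. The single new stereocentre, the quaternary C2 (R), is controlled by the catalyst alone, which decides which face of the planar olate meets the acyl carbon inside the ion pair. Two selectivities are needed, carbon over oxygen and one face over the other: acylation at oxygen merely returns 13 and stays reversible under catalysis, whereas 15 is a non-enolisable diketone whose ring ketone is stabilised by the three donor oxygens O1, 4-O and 6-O in ortho and para positions, so the material should drain to carbon, and the lack of an alpha hydrogen in the aroyl group rules out a ketene pathway that would bypass the chiral ion pair. The axis between benzofuran C2 and flavonol C8 of 13 has only oxygen substituents and a five-membered ring beside it and should rotate fast at 50 °C, so that the substrate acts as one achiral species and no kinetic resolution of rotamers interferes.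

Step 9
Reactants: 15 (R)-2-[4-(benzyloxy)benzoyl]-2-(3,5,7,4'-tetra-O-benzylkaempferol-8-yl)-4,6-bis(benzyloxy)benzofuran-3(2H)-one
Product: 17 target CNP0283000.1 (spiro carbon S; hemiketal carbon R), via ring-opened heptaphenol diketone 16 (not isolated)
Conditions: H2 (1 atm), 10% Pd/C, EtOAc/THF (1:1), rt; filtration under Ar, neutral to faintly acidic work-up, no base, no alcohol solvent
Reagents that add atoms: none
Why: Catalytic hydrogenolysis of aryl benzyl ethers followed by ring-chain tautomerism: all seven O–CH2Ph bonds are cleaved under neutral conditions that leave the chromone, both ketones and the non-enolisable quaternary centre untouched, the freed flavonol 7-OH then adds 5-exo-trig to the neighbouring aroyl carbonyl (the ring ketone C3=O is deactivated by O1, the 6-OH and the chelating 4-OH), and because this addition is reversible the hemiketal carbon should settle under thermodynamic control, relayed from the fixed spiro carbon, as the R epimer with its OH on the side of C3=O, where it can hydrogen-bond, and the 4-hydroxyphenyl group on the side of the ring oxygen O1.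

**Compound list**

1 | kaempferol, 3,5,7-trihydroxy-2-(4-hydroxyphenyl)-4H-chromen-4-one | O=c1c(O)c(-c2ccc(O)cc2)oc2cc(O)cc(O)c12 | starting material
2 | 3,5,7-tris(benzyloxy)-2-[4-(benzyloxy)phenyl]-4H-chromen-4-one (3,5,7,4'-tetra-O-benzylkaempferol) | O=c1c(OCc2ccccc2)c(-c2ccc(OCc3ccccc3)cc2)oc2cc(OCc3ccccc3)cc(OCc3ccccc3)c12 | intermediate
3 | 3,5,7-tris(benzyloxy)-2-[4-(benzyloxy)phenyl]-8-iodo-4H-chromen-4-one | O=c1c(OCc2ccccc2)c(-c2ccc(OCc3ccccc3)cc2)oc2c(I)c(OCc3ccccc3)cc(OCc3ccccc3)c12 | intermediate
4 | 4,6-dihydroxybenzofuran-3(2H)-one | O=C1COc2cc(O)cc(O)c12 | starting material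
5 | 4,6-bis(benzyloxy)benzofuran-3(2H)-one | O=C1COc2cc(OCc3ccccc3)cc(OCc3ccccc3)c12 | intermediate
6 | potassium 4,6-bis(benzyloxy)benzofuran-3-olate | [K+].[O-]c1coc2cc(OCc3ccccc3)cc(OCc3ccccc3)c12 | intermediate
7 | 4,6-bis(benzyloxy)-3-(methoxymethoxy)benzofuran | COCOc1coc2cc(OCc3ccccc3)cc(OCc3ccccc3)c12 | intermediate
8 | [4,6-bis(benzyloxy)-3-(methoxymethoxy)benzofuran-2-yl]lithium | [Li]c1oc2cc(OCc3ccccc3)cc(OCc3ccccc3)c2c1OCOC | intermediate
9 | [4,6-bis(benzyloxy)-3-(methoxymethoxy)benzofuran-2-yl]zinc chloride | Cl[Zn]c1oc2cc(OCc3ccccc3)cc(OCc3ccccc3)c2c1OCOC | intermediate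
10 | 3,5,7-tris(benzyloxy)-2-[4-(benzyloxy)phenyl]-8-[4,6-bis(benzyloxy)-3-(methoxymethoxy)benzofuran-2-yl]-4H-chromen-4-one | COCOc1c(-c2c(OCc3ccccc3)cc(OCc3ccccc3)c3c(=O)c(OCc4ccccc4)c(-c4ccc(OCc5ccccc5)cc4)oc23)oc2cc(OCc3ccccc3)cc(OCc3ccccc3)c12 | intermediate
11 | 3,5,7-tris(benzyloxy)-2-[4-(benzyloxy)phenyl]-8-[4,6-bis(benzyloxy)-3-oxo-2,3-dihydrobenzofuran-2-yl]-4H-chromen-4-one, racemic and configurationally labile at benzofuranone C2 | O=C1C(c2c(OCc3ccccc3)cc(OCc3ccccc3)c3c(=O)c(OCc4ccccc4)c(-c4ccc(OCc5ccccc5)cc4)oc23)Oc2cc(OCc3ccccc3)cc(OCc3ccccc3)c12 | intermediate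
12 | 4-(benzyloxy)benzoyl chloride | O=C(Cl)c1ccc(OCc2ccccc2)cc1 | starting material
13 | 4,6-bis(benzyloxy)-2-{3,5,7-tris(benzyloxy)-2-[4-(benzyloxy)phenyl]-4-oxo-4H-chromen-8-yl}benzofuran-3-yl 4-(benzyloxy)benzoate, achiral | O=C(Oc1c(-c2c(OCc3ccccc3)cc(OCc3ccccc3)c3c(=O)c(OCc4ccccc4)c(-c4ccc(OCc5ccccc5)cc4)oc23)oc2cc(OCc3ccccc3)cc(OCc3ccccc3)c12)c1ccc(OCc2ccccc2)cc1 | intermediate
14 | ion pair of 1-[4-(benzyloxy)benzoyl]-HyperBTM isothiouronium and the 2-(flavonol-8-yl)-4,6-bis(benzyloxy)benzofuran-3-olate, configuration of HyperBTM not encoded in the SMILES | CC(C)C1CN2c3ccccc3SC2=[N+](C(=O)c2ccc(OCc3ccccc3)cc2)C1c1ccccc1.[O-]c1c(-c2c(OCc3ccccc3)cc(OCc3ccccc3)c3c(=O)c(OCc4ccccc4)c(-c4ccc(OCc5ccccc5)cc4)oc23)oc2cc(OCc3ccccc3)cc(OCc3ccccc3)c12 | intermediate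
15 | (R)-8-{4,6-bis(benzyloxy)-2-[4-(benzyloxy)benzoyl]-3-oxo-2,3-dihydrobenzofuran-2-yl}-3,5,7-tris(benzyloxy)-2-[4-(benzyloxy)phenyl]-4H-chromen-4-one | O=C1c2c(OCc3ccccc3)cc(OCc3ccccc3)cc2O[C@@]1(C(=O)c1ccc(OCc2ccccc2)cc1)c1c(OCc2ccccc2)cc(OCc2ccccc2)c2c(=O)c(OCc3ccccc3)c(-c3ccc(OCc4ccccc4)cc3)oc12 | intermediate
16 | (R)-8-[4,6-dihydroxy-2-(4-hydroxybenzoyl)-3-oxo-2,3-dihydrobenzofuran-2-yl]-3,5,7-trihydroxy-2-(4-hydroxyphenyl)-4H-chromen-4-one | O=C1c2c(O)cc(O)cc2O[C@@]1(C(=O)c1ccc(O)cc1)c1c(O)cc(O)c2c(=O)c(O)c(-c3ccc(O)cc3)oc12 | intermediate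
17 | CNP0283000.1, (2S,8'R)-3',4,5',6,8'-pentahydroxy-2',8'-bis(4-hydroxyphenyl)spiro[benzofuran-2,9'-furo[2,3-h]chromene]-3,4'(8'H)-dione | O=C1c2c(O)cc(O)cc2O[C@@]12c1c(cc(O)c3c(=O)c(O)c(-c4ccc(O)cc4)oc13)O[C@]2(O)c1ccc(O)cc1 | target

**Step count**

Total step count: 9.
Longest linear sequence: 7 steps, by either branch (steps 1, 2, 5, 6, 7, 8, 9 or steps 3, 4, 5, 6, 7, 8, 9).

**Steps most likely to fail**

1. Step 8 (bears the label). The ion pair may collapse only at oxygen, so that the shift does not turn over at the crowded C2. The equilibrium may not lie far enough on the carbon side. The facial selectivity may also erode at the temperature needed.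
The fallback uses known chemistry, sets out from 11 and comes back at 15. The carbon–carbon bond is made with an aldehyde, which cannot be held at oxygen, and the ketone is installed afterwards by oxidation. Ketone 11 is silylated (TMSOTf, Et3N, CH2Cl2, 0 °C) to the 3-(trimethylsilyloxy)benzofuran F1. A Mukaiyama aldol addition of F1 to commercial 4-(benzyloxy)benzaldehyde (BF3·OEt2, CH2Cl2, −78 °C, mildly acidic work-up) gives the racemic beta-hydroxy ketone F2 as a mixture of carbinol epimers. Dess–Martin oxidation (CH2Cl2, NaHCO3, rt) erases the carbinol centre and gives the racemic diketone F3. Preparative chromatography on a chiral stationary phase then separates 15 from its (S)-enantiomer F4.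

2. Step 5. Oxidative addition and reductive elimination at the di-ortho-substituted aryl iodide may be slow. Protodemetalation of the electron-rich benzofuranylzinc, homocoupling and hydrodeiodination could then take over.
The fallback sets out from 3 and 7 and comes back at 10. The roles of the partners are exchanged, so that the metal sits on the robust flavonol and the halide on the small benzofuran. Miyaura borylation of 3 (B2pin2, PdCl2(dppf), KOAc, dioxane, 90 °C) gives the flavonol 8-pinacolboronate F5. Compound 7 is lithiated to 8 as before and quenched with iodine (I2, THF, −78 °C) to give 2-iodo-4,6-bis(benzyloxy)-3-(methoxymethoxy)benzofuran F6. Suzuki–Miyaura coupling of F5 with F6 (Pd(OAc)2, SPhos, K3PO4, toluene/water, 80 °C) gives 10. Oxidative addition then occurs at an unhindered 2-iodobenzofuran, and flavone 8-boronates are established partners in biflavone synthesis.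

3. Step 9. Over-reduction may occur, either by hydrogenolysis of the benzylic carbon–oxygen bonds at the spiro and hemiketal carbons or by reduction of the aroyl ketone. The hindered benzyl ethers may be cleaved incompletely. Retro-Claisen opening of the diketone during work-up is a further risk.
The fallback sets out from 15 and comes back at 17 by way of 16. It is a non-reductive Lewis-acid dealkylation with a cation scavenger (BCl3, pentamethylbenzene, CH2Cl2, −78 °C, quench with pH 5 phosphate buffer). The benzyl groups leave as cations that are trapped by Friedel–Crafts alkylation of the scavenger. No hydrogen and no metal surface is present, so nothing can be reduced, and the medium stays acidic throughout. No compound outside the list arises (F0).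

**Further compounds**

F1 | step 8 | 8-[4,6-bis(benzyloxy)-3-(trimethylsilyloxy)benzofuran-2-yl]-3,5,7-tris(benzyloxy)-2-[4-(benzyloxy)phenyl]-4H-chromen-4-one | C[Si](C)(C)Oc1c(-c2c(OCc3ccccc3)cc(OCc3ccccc3)c3c(=O)c(OCc4ccccc4)c(-c4ccc(OCc5ccccc5)cc4)oc23)oc2cc(OCc3ccccc3)cc(OCc3ccccc3)c12
F2 | step 8 | 8-{4,6-bis(benzyloxy)-2-[[4-(benzyloxy)phenyl](hydroxy)methyl]-3-oxo-2,3-dihydrobenzofuran-2-yl}-3,5,7-tris(benzyloxy)-2-[4-(benzyloxy)phenyl]-4H-chromen-4-one, racemic, mixture of carbinol epimers | O=C1c2c(OCc3ccccc3)cc(OCc3ccccc3)cc2OC1(C(O)c1ccc(OCc2ccccc2)cc1)c1c(OCc2ccccc2)cc(OCc2ccccc2)c2c(=O)c(OCc3ccccc3)c(-c3ccc(OCc4ccccc4)cc3)oc12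
F3 | step 8 | racemic 8-{4,6-bis(benzyloxy)-2-[4-(benzyloxy)benzoyl]-3-oxo-2,3-dihydrobenzofuran-2-yl}-3,5,7-tris(benzyloxy)-2-[4-(benzyloxy)phenyl]-4H-chromen-4-one | O=C1c2c(OCc3ccccc3)cc(OCc3ccccc3)cc2OC1(C(=O)c1ccc(OCc2ccccc2)cc1)c1c(OCc2ccccc2)cc(OCc2ccccc2)c2c(=O)c(OCc3ccccc3)c(-c3ccc(OCc4ccccc4)cc3)oc12
F4 | step 8 | (S)-8-{4,6-bis(benzyloxy)-2-[4-(benzyloxy)benzoyl]-3-oxo-2,3-dihydrobenzofuran-2-yl}-3,5,7-tris(benzyloxy)-2-[4-(benzyloxy)phenyl]-4H-chromen-4-one | O=C1c2c(OCc3ccccc3)cc(OCc3ccccc3)cc2O[C@]1(C(=O)c1ccc(OCc2ccccc2)cc1)c1c(OCc2ccccc2)cc(OCc2ccccc2)c2c(=O)c(OCc3ccccc3)c(-c3ccc(OCc4ccccc4)cc3)oc12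
F5 | step 5 | 3,5,7-tris(benzyloxy)-2-[4-(benzyloxy)phenyl]-8-(4,4,5,5-tetramethyl-1,3,2-dioxaborolan-2-yl)-4H-chromen-4-one | O=c1c(OCc2ccccc2)c(-c2ccc(OCc3ccccc3)cc2)oc2c(B3OC(C)(C)C(C)(C)O3)c(OCc3ccccc3)cc(OCc3ccccc3)c12
F6 | step 5 | 2-iodo-4,6-bis(benzyloxy)-3-(methoxymethoxy)benzofuran | COCOc1c(I)oc2cc(OCc3ccccc3)cc(OCc3ccccc3)c12
F0 | step 9 | none | none
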